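**Retrosynthetic overview**
1. The last disconnection is the C7–O–CH2 aryl ether (Mitsunobu), giving 7-hydroxy-6,8-dimethoxycoumarin (10) and the (2R,3R)-epoxy diol 16.
2. The strategy rests on the C4–C4a bond of the pyranone ring: C4a is the only unsubstituted benzene carbon ortho to O1 and lies para to O7. This bond is made by gold-catalysed 6-endo hydroarylation of aryl propiolate 8.
3. Propiolate 8 comes from 2,6-dimethoxyphenol: O7 is marked from the start as an isopropyl ether, O1 is introduced by ortho-lithiation/borylation/oxidation, then esterified.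
4. Epoxy diol 16 comes from geranyl acetate: terminal hydroxyselenenylation and selenoxide elimination, deacetylation, then Sharpless epoxidation with D-(−)-diethyl tartrate sets both stereocentres.
5. Ring order: the benzene ring is bought, the pyranone ring closes in step 4, the oxirane in step 9, and the two halves are joined in step 10.

Key step: step 4

Remark on the chemistry: geranyl acetate is used as the commercial form of the geraniol unit, and the oxirane is installed only after the terminal oxidation, so the acid-labile epoxide never meets the selenium electrophile. The (2R,3R) assignment of the target was derived from its SMILES; D-(−)-diethyl tartrate is chosen because the L-(+)-ester gives (2S,3S)-epoxides from E-allylic alcohols of this type.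

**Step 1**
Reactants: 1 2,6-dimethoxyphenol; 2 2-bromopropane
Product: 3 1,3-dimethoxy-2-(propan-2-yloxy)benzene
Conditions: K2CO3, DMF, 70 °C
Reagents that add atoms: none
Why: Williamson ether synthesis, in which the phenoxide of 1 is O-alkylated by the secondary bromide in a dipolar aprotic solvent, marking the future O7 as the one oxygen that can later be freed in the presence of methyl ethers.

**Step 2**
Reactants: 3 1,3-dimethoxy-2-(propan-2-yloxy)benzene
Product: 6 2,4-dimethoxy-3-(propan-2-yloxy)phenol, via aryllithium 4 (not isolated), via arylboronate 5 (not isolated)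
Conditions: nBuLi, TMEDA, THF, 0 °C; B(OMe)3, −78 °C → rt; AcOH, 30% H2O2, 0 °C → rt
Reagents that add atoms: hydrogen peroxide, OO
Why: Directed ortho-metalation, borylation and oxidation, in which a methoxy oxygen guides nBuLi to the adjacent ring carbon (the two such carbons of 3 are equivalent and are the only ones next to an alkoxy group), B(OMe)3 traps the aryllithium, and peroxide-induced 1,2-shift of the aryl group from boron to oxygen gives the phenol.

**Step 3**
Reactants: 6 2,4-dimethoxy-3-(propan-2-yloxy)phenol; 7 propiolic acid
Product: 8 2,4-dimethoxy-3-(propan-2-yloxy)phenyl prop-2-ynoate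
Conditions: DCC, DMAP (cat.), CH2Cl2, −20 → 0 °C
Reagents that add atoms: none
Why: Carbodiimide (Steglich-type) esterification, in which DCC turns propiolic acid into the O-acylisourea that acylates the phenol at low temperature, where conjugate addition to the ynoate should be slow.

**Step 4**
Reactants: 8 2,4-dimethoxy-3-(propan-2-yloxy)phenyl prop-2-ynoate
Product: 9 6,8-dimethoxy-7-(propan-2-yloxy)-2H-chromen-2-one
Conditions: (Ph3P)AuNTf2 (5 mol %), 1,2-dichloroethane, rt → 60 °C
Reagents that add atoms: none
Why: The cationic monovalent gold centre π-activates the terminal alkyne of 8, and the arene carbon ortho to the ester oxygen attacks the terminal alkyne carbon anti to gold; the resulting vinylgold arenium ion rearomatizes by proton loss and protodeauration releases the C3=C4 alkene of the lactone. The closest known reaction type is the gold-catalysed intramolecular hydroarylation of aryl propiolates to coumarins. The pyranone ring closes in the 6-endo-dig mode with formation of the C4–C4a bond. No stereocentre is formed. The step needs ortho attack to win over ipso attack at the oxygen-bearing carbon: the other ortho carbon carries a methoxy group, so only the carbon para to the isopropoxy oxygen can lose a proton, and the unsubstituted alkyne terminus reaches it through an unstrained six-membered transition state, whereas ipso attack would need a strained spiro five-membered cation. Because the isopropoxy group is twisted by its two methoxy neighbours, its donation to the attacking carbon is weakened, so mild heating is planned.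

**Step 5**
Reactants: 9 6,8-dimethoxy-7-(propan-2-yloxy)-2H-chromen-2-one
Product: 10 7-hydroxy-6,8-dimethoxy-2H-chromen-2-one (isofraxidin)
Conditions: BCl3, CH2Cl2, −78 → 0 °C; aqueous work-up
Reagents that add atoms: none
Why: Lewis-acid ether cleavage, in which BCl3 binds the crowded central ether oxygen and the secondary isopropyl group leaves as 2-chloropropane much more readily than a methyl group, so the two methyl ethers and the lactone should survive at low temperature.

**Step 6**
Reactants: 11 geranyl acetate
Product: 12 (2E)-7-hydroxy-3,7-dimethyl-6-(phenylselanyl)oct-2-en-1-yl acetate (racemic at C6)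
Conditions: PhSeCl, MeCN/H2O (5:1), rt
Reagents that add atoms: benzeneselenenyl chloride, Cl[Se]c1ccccc1; water, O
Why: Hydroxyselenenylation, in which the selenium electrophile adds to the more electron-rich remote 6,7-alkene (the 2,3-alkene is deactivated by the allylic acetate) and water opens the seleniranium ion at the tertiary carbon in the Markovnikov sense, the selenium-bearing carbon being a racemic centre that is removed in step 7.

**Step 7**
Reactants: 12 (2E)-7-hydroxy-3,7-dimethyl-6-(phenylselanyl)oct-2-en-1-yl acetate
Product: 14 (2E,5E)-7-hydroxy-3,7-dimethylocta-2,5-dien-1-yl acetate, via selenoxide 13 (not isolated)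
Conditions: 30% H2O2, pyridine, CH2Cl2, 0 °C → rt
Reagents that add atoms: none
Why: Selenide oxidation followed by selenoxide syn-elimination, which can only take a hydrogen from C5 because C7 carries none, and should therefore give the E-configured allylic tertiary alcohol.

**Step 8**
Reactants: 14 (2E,5E)-7-hydroxy-3,7-dimethylocta-2,5-dien-1-yl acetate
Product: 15 (2E,5E)-3,7-dimethylocta-2,5-diene-1,7-diol
Conditions: K2CO3 (cat.), MeOH, rt
Reagents that add atoms: none
Why: Base-catalysed transesterification with methanol removes the acetate under conditions too mild to move the skipped diene into conjugation.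

**Step 9**
Reactants: 15 (2E,5E)-3,7-dimethylocta-2,5-diene-1,7-diol
Product: 16 [(2R,3R)-3-[(2E)-4-hydroxy-4-methylpent-2-en-1-yl]-3-methyloxiran-2-yl]methanol
Conditions: Ti(OiPr)4 (0.5 equiv), D-(−)-diethyl tartrate (0.6 equiv), tBuOOH (in isooctane), 4 Å MS, CH2Cl2, −20 °C
Reagents that add atoms: tert-butyl hydroperoxide, CC(C)(C)OO
Why: Sharpless asymmetric epoxidation, in which the primary allylic alkoxide binds the titanium–tartrate complex and the D-(−)-tartrate ligand directs oxygen to the alkene face that gives the (2R,3R)-oxirane, the E-geometry fixing CH2OH and the C3 chain trans so that both stereocentres are set in this step, while the hindered tertiary allylic alcohol and its disubstituted alkene should react far more slowly.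

**Step 10**
Reactants: 10 7-hydroxy-6,8-dimethoxy-2H-chromen-2-one; 16 [(2R,3R)-3-[(2E)-4-hydroxy-4-methylpent-2-en-1-yl]-3-methyloxiran-2-yl]methanol
Product: 17 7-{[(2R,3R)-3-[(2E)-4-hydroxy-4-methylpent-2-en-1-yl]-3-methyloxiran-2-yl]methoxy}-6,8-dimethoxy-2H-chromen-2-one (CNP0325711.2)
Conditions: PPh3, DIAD, THF, 0 °C → rt
Reagents that add atoms: none
Why: Mitsunobu etherification, in which the acidic 7-hydroxycoumarin protonates the PPh3–DIAD betaine and its phenoxide displaces the oxyphosphonium of the primary alcohol by SN2 at the non-stereogenic CH2, so both oxirane stereocentres stay untouched and the tertiary alcohol is too hindered to be activated.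

**Compound list**
1 | 2,6-dimethoxyphenol | COc1cccc(OC)c1O | starting material
2 | 2-bromopropane | CC(C)Br | starting material
3 | 1,3-dimethoxy-2-(propan-2-yloxy)benzene | COc1cccc(OC)c1OC(C)C | intermediate
4 | [2,4-dimethoxy-3-(propan-2-yloxy)phenyl]lithium | [Li]c1ccc(OC)c(OC(C)C)c1OC | intermediate
5 | dimethyl [2,4-dimethoxy-3-(propan-2-yloxy)phenyl]boronate | COB(OC)c1ccc(OC)c(OC(C)C)c1OC | intermediate
6 | 2,4-dimethoxy-3-(propan-2-yloxy)phenol | COc1ccc(O)c(OC)c1OC(C)C | intermediate
7 | propiolic acid (prop-2-ynoic acid) | C#CC(=O)O | starting material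
8 | 2,4-dimethoxy-3-(propan-2-yloxy)phenyl prop-2-ynoate | C#CC(=O)Oc1ccc(OC)c(OC(C)C)c1OC | intermediate
9 | 6,8-dimethoxy-7-(propan-2-yloxy)-2H-chromen-2-one | COc1cc2ccc(=O)oc2c(OC)c1OC(C)C | intermediate
10 | 7-hydroxy-6,8-dimethoxy-2H-chromen-2-one (isofraxidin) | COc1cc2ccc(=O)oc2c(OC)c1O | intermediate
11 | geranyl acetate, (2E)-3,7-dimethylocta-2,6-dien-1-yl acetate | CC(=O)OC/C=C(\C)CCC=C(C)C | starting material
12 | (2E)-7-hydroxy-3,7-dimethyl-6-(phenylselanyl)oct-2-en-1-yl acetate, racemic at C6 | CC(=O)OC/C=C(\C)CCC([Se]c1ccccc1)C(C)(C)O | intermediate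
13 | (2E)-7-hydroxy-3,7-dimethyl-6-(phenylseleninyl)oct-2-en-1-yl acetate (selenoxide) | CC(=O)OC/C=C(\C)CCC([Se](=O)c1ccccc1)C(C)(C)O | intermediate
14 | (2E,5E)-7-hydroxy-3,7-dimethylocta-2,5-dien-1-yl acetate | CC(=O)OC/C=C(\C)C/C=C/C(C)(C)O | intermediate
15 | (2E,5E)-3,7-dimethylocta-2,5-diene-1,7-diol | OC/C=C(\C)C/C=C/C(C)(C)O | intermediate
16 | [(2R,3R)-3-[(2E)-4-hydroxy-4-methylpent-2-en-1-yl]-3-methyloxiran-2-yl]methanol | OC[C@H]1O[C@]1(C)C/C=C/C(C)(C)O | intermediate
17 | 7-{[(2R,3R)-3-[(2E)-4-hydroxy-4-methylpent-2-en-1-yl]-3-methyloxiran-2-yl]methoxy}-6,8-dimethoxy-2H-chromen-2-one | COc1cc2ccc(=O)oc2c(OC)c1OC[C@H]1O[C@]1(C)C/C=C/C(C)(C)O | target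

**Step count**
Total: 10 steps. Longest linear sequence: 6 steps (steps 1–5, then step 10); the side-chain branch is 5 steps (steps 6–10).

**Steps most likely to fail**

Step 4. The ring closure may be slow because the twisted isopropoxy group donates poorly to the attacking carbon. Ipso attack followed by an acyloxy shift could divert material to an isomeric coumarin, and adventitious water could hydrate the activated alkyne. The fallback builds the pyranone from the other side, by C-formylation and olefination, and sets out from phenol 6. Ortho-formylation with MgCl2, Et3N and paraformaldehyde in MeCN at reflux can only occur at the one free ortho carbon and should give 2-hydroxy-3,5-dimethoxy-4-(propan-2-yloxy)benzaldehyde F1. Wittig reaction with Ph3P=CHCO2Et should give ethyl (2E)-3-[2-hydroxy-3,5-dimethoxy-4-(propan-2-yloxy)phenyl]prop-2-enoate F2. Heating F2 in N,N-diethylaniline at reflux should isomerize the alkene and lactonize with loss of ethanol, returning to the route at coumarin 9.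

Step 9. The free tertiary hydroxyl can also bind titanium, which may erode the enantioselectivity, stall turnover, or direct some oxidation to the 5,6-alkene. The fallback masks that hydroxyl and sets out from acetate 14. TESOTf and 2,6-lutidine in CH2Cl2 should give (2E,5E)-3,7-dimethyl-7-[(triethylsilyl)oxy]octa-2,5-dien-1-yl acetate F3. K2CO3 in MeOH should then give (2E,5E)-3,7-dimethyl-7-[(triethylsilyl)oxy]octa-2,5-dien-1-ol F4, now a simple geraniol-type mono-alcohol. Epoxidation with Ti(OiPr)4, D-(−)-diethyl tartrate and tBuOOH should give [(2R,3R)-3-methyl-3-[(2E)-4-methyl-4-[(triethylsilyl)oxy]pent-2-en-1-yl]oxiran-2-yl]methanol F5. Bu4NF in THF removes the silyl group and returns to the route at epoxy diol 16.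

Step 10. Activation of the alcohol may be followed by slow attack of the doubly ortho-substituted phenoxide, so that the reduced azodicarboxylate is alkylated instead or the oxyphosphonium decomposes. The fallback replaces the redox condensation by a sulfonate alkylation and sets out from epoxy diol 16. TsCl, Et3N and catalytic DMAP in CH2Cl2 at 0 °C should sulfonylate only the primary hydroxyl and give [(2R,3R)-3-[(2E)-4-hydroxy-4-methylpent-2-en-1-yl]-3-methyloxiran-2-yl]methyl 4-methylbenzenesulfonate F6. Treating F6 with phenol 10 and Cs2CO3 in DMF should give direct displacement at CH2, since the quaternary oxirane carbon blocks the alternative epoxide-opening path, returning to the route at target 17.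

**Further compounds**
F1 | step 4 | 2-hydroxy-3,5-dimethoxy-4-(propan-2-yloxy)benzaldehyde | O=Cc1cc(OC)c(OC(C)C)c(OC)c1O
F2 | step 4 | ethyl (2E)-3-[2-hydroxy-3,5-dimethoxy-4-(propan-2-yloxy)phenyl]prop-2-enoate | CCOC(=O)/C=C/c1cc(OC)c(OC(C)C)c(OC)c1O
F3 | step 9 | (2E,5E)-3,7-dimethyl-7-[(triethylsilyl)oxy]octa-2,5-dien-1-yl acetate | CC(=O)OC/C=C(\C)C/C=C/C(C)(C)O[Si](CC)(CC)CC
F4 | step 9 | (2E,5E)-3,7-dimethyl-7-[(triethylsilyl)oxy]octa-2,5-dien-1-ol | OC/C=C(\C)C/C=C/C(C)(C)O[Si](CC)(CC)CC
F5 | step 9 | [(2R,3R)-3-methyl-3-[(2E)-4-methyl-4-[(triethylsilyl)oxy]pent-2-en-1-yl]oxiran-2-yl]methanol | OC[C@H]1O[C@]1(C)C/C=C/C(C)(C)O[Si](CC)(CC)CC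
F6 | step 10 | [(2R,3R)-3-[(2E)-4-hydroxy-4-methylpent-2-en-1-yl]-3-methyloxiran-2-yl]methyl 4-methylbenzenesulfonate | Cc1ccc(cc1)S(=O)(=O)OC[C@H]1O[C@]1(C)C/C=C/C(C)(C)O
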